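(The numbers in the tables are simulated on assumed constants; scatter was added.)

Answer 4 questions about L: the order of the set-ups, then the fraction of the charge found as L in blue, grey and red.

| flask | Q | G | J | remark | time |
|---|---|---|---|---|---|
| alder | 20 mM | 4 mM | 0.5 mol% | run made earlier |  |
| cedar | 20 mM | 4 mM | 0.25 mol% | run made earlier |  |
| maple | 20 mM | 4 mM | 1 mol% | run made earlier |  |
| larch | 20 mM | 8 mM | 0.5 mol% | run made earlier |  |
| blue | 20 mM | 4.00 mM | 0.5 mol% | a single well-mixed tank run continuously and read at steady state, 15 h in it on average |  |
| grey | 20 mM (fed, over 12.0 h) | 4.00 mM | 0.5 mol% | all but Q at the start; Q goes in evenly over 12.0 h, the run ends at 15 h | 15 h |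
| red | 20 mM | 4.00 mM | 0.5 mol% | everything together in a closed stirred flask, run for 15 h | 15 h |

- alder (time / h: L / %, X / %): 0.667: 7.8, 0.3; 2.00: 20.8, 1.9; 3.00: 27.2, 3.4; 5.00: 35.0, 6.8; 6.00: 37.1, 7.8; 10.0: 38.4, 12.7
- cedar (time / h: L / %, X / %): 1.33: 15.4, 0.5; 4.00: 35.1, 2.9; 6.00: 42.8, 4.5; 10.0: 49.3, 7.9; 15.0: 48.1, 9.4; 20.0: 43.2, 9.7
- maple (time / h: L / %, X / %): 3.00: 24.3, 6.3; 6.00: 28.5, 13.4; 10.0: 24.6, 19.0; 12.0: 21.5, 18.9; 15.0: 16.9, 18.1; 20.0: 10.1, 13.8
- larch (time / h: L / %, X / %): 4.00: 28.0, 4.2; 8.00: 32.1, 10.0; 10.0: 31.4, 10.9; 15.0: 25.5, 11.7; 20.0: 18.9, 10.3

(readings scatter by 0.3 percentage points)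

- the stated concentrations are those of everything mixed, before any reaction; amounts are the same in each set-up
- the earlier runs were read with a standard deviation of 0.3 percentage points
- the feed brings no volume worth counting
- the earlier runs were made in a closed, stirred flask

1. order of the set-ups by the amount of L at the outlet or at the end, in percent of the Q put in, highest first (blue / grey / red)
2. amount of L at the outlet or at the end, in percent of the Q put in, blue
3. amount of L at the outlet or at the end, in percent of the Q put in, grey
4. amount of L at the outlet or at the end, in percent of the Q put in, red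

Read the alder table, because it has the loading asked for. Take the first row: L stands at 7.8% after 0.667 h, so a reading of the starting gain of L, as a fraction of the charge, is about 0.117 /h. Set the second row against it: X grows by 1.60% of the charge while L averages 14.3%. Divide that mean L by the X made per hour to get the life of L at this loading, 11.9 h. Treat it as a pseudo-first-order life and as a rough reading, since each value carries a scatter of 0.3 percentage points and the X read is what stands in the flask, not what was formed.

Now take the last rows: L goes from 37.1% to 38.4%, so gain there nearly matches loss. That loss is 0.0322 /h, about a quarter of the starting gain.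

Carry the life to blue, where material stays 15 h on average, longer than the life. Of the L formed in that tank, the share leaving as L is the life over the life plus the stay, 44.3%. Taking Q to L at the starting rate and counting no other loss of Q, I reckon blue at 28.2%.

The forecast gives less for blue, 25%, with grey 35% and red 32%, so its order is grey > red > blue. It adds: “Grey over red is a close call”.

The flask gives grey > red > blue: blue 26.0%, grey 35.7%, red 32.6%.

    Q → L (k = 0.140 /h)
    J + L → J + X (k = 830 /M/h)
    Q + G → E (k = 27.0 /M/h)
    X → Z (k = 0.190 /h)

Blue's outlet also holds 8.41% X and 24.0% Z, together 32.4% of the charge. Put the life to work on blue: outlet L times the stay, over the life, gives 32.8% passed on from L. In red, X and Z at the end come to 39.8%, and the same life turns that into a mean L of about 31.6% over the 15 h.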